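The cyclohexene is disconnected at C5–C6 (shikimate numbering: C1 carries CO2Me, C2 is the vinyl CH, C3–C5 the acyloxy carbons, C6 the ring CH2). C6 is β to the ester carbonyl and C2 is allylic, so the open form is an aldehyde at C5 tethered to a Baylis–Hillman acetate (C6H2=C1(CO2Me)–C2H–OAc) on the erythrose-derived cis-acetonide of C3/C4. One SmI2 operation closes the ring (C5 ketyl onto C6, 6-endo), sets the C5 carbinol trans to O4 under control of C4, and expels the C2 acetate to place the alkene at C1=C2. Orthoester-directed O3 acetylation and double esterification with (R)-2-methylbutanoic acid complete the target.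

Key step: step 6

Remark on the chemistry: both 2-methylbutanoyl groups of the target are (R)-configured, so (R)-2-methylbutanoic acid is the acylating acid. The carbinol carbon created in step 4 (the future C2) is carried as an epimer mixture because it becomes sp2 in step 6.

Step 1
Reactants: 1 2,3-O-isopropylidene-D-erythronolactone
Product: 2 2,3-O-isopropylidene-D-erythrofuranose (lactol, anomer mixture)
Conditions: DIBAL-H (1.1 equiv), CH2Cl2, −78 °C; MeOH, aq. Rochelle salt
Reagents that add atoms: none
Why: Partial reduction of a γ-lactone with DIBAL-H at low temperature stops at the aluminium lactolate and gives the lactol on work-up, with both dioxolane stereocentres untouched.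

Step 2
Reactants: 2 2,3-O-isopropylidene-D-erythrofuranose
Product: 3 [(4R,5S)-2,2-dimethyl-5-vinyl-1,3-dioxolan-4-yl]methanol
Conditions: Ph3PCH3Br (3 equiv), KOtBu (3 equiv), THF, 0 °C → reflux
Reagents that add atoms: methyltriphenylphosphonium bromide, C[P+](c1ccccc1)(c1ccccc1)c1ccccc1.[Br-]
Why: Wittig methylenation of the open hydroxy-aldehyde tautomer of the lactol with excess non-stabilised ylide should turn the future C5 into a vinyl group (a latent aldehyde) and free the primary alcohol at the future C2.

Step 3
Reactants: 3 [(4R,5S)-2,2-dimethyl-5-vinyl-1,3-dioxolan-4-yl]methanol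
Product: 4 (4S,5S)-2,2-dimethyl-5-vinyl-1,3-dioxolane-4-carbaldehyde
Conditions: Dess–Martin periodinane (1.2 equiv), CH2Cl2, 0 °C → rt; crude aldehyde used at once
Reagents that add atoms: none
Why: Dess–Martin oxidation is non-basic, so the α-alkoxy aldehyde should form without epimerisation of the cis-dioxolane centre next to the carbonyl.

Step 4
Reactants: 4 (4S,5S)-2,2-dimethyl-5-vinyl-1,3-dioxolane-4-carbaldehyde; 5 methyl propiolate
Product: 7 methyl 2-{acetoxy[(4S,5S)-2,2-dimethyl-5-vinyl-1,3-dioxolan-4-yl]methyl}prop-2-enoate (epimer mixture at the acetoxy carbon), via diisobutylaluminium Baylis–Hillman alkoxide 6 (not isolated)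
Conditions: 5, DIBAL-H, NMO, THF, 0 °C; then 4, 0 °C → rt; then pyridine, DMAP, Ac2O, 0 °C → rt
Reagents that add atoms: acetic anhydride, CC(=O)OC(C)=O
Why: Hydroalumination of the propiolate gives the α-aluminoacrylate, whose 1,2-addition to the aldehyde is a fast, non-basic equivalent of the Morita–Baylis–Hillman reaction (vinylalumination), and the aluminium alkoxide is acetylated in the same flask; the new carbinol centre need not be controlled.

Step 5
Reactants: 7 methyl 2-{acetoxy[(4S,5S)-2,2-dimethyl-5-vinyl-1,3-dioxolan-4-yl]methyl}prop-2-enoate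
Product: 8 methyl 2-{acetoxy[(4R,5R)-5-formyl-2,2-dimethyl-1,3-dioxolan-4-yl]methyl}prop-2-enoate
Conditions: O3 (1 equiv, Sudan Red end point), CH2Cl2, −78 °C; Me2S, −78 °C → rt
Reagents that add atoms: ozone, [O-][O+]=O
Why: In this ozonolysis with reductive work-up the monosubstituted vinyl group should react far faster with electrophilic ozone than the acrylate double bond, which is deactivated by the ester and the allylic acetate, so only the C5 aldehyde is unveiled.

Step 6
Reactants: 8 methyl 2-{acetoxy[(4R,5R)-5-formyl-2,2-dimethyl-1,3-dioxolan-4-yl]methyl}prop-2-enoate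
Product: 9 methyl 3,4-O-isopropylideneshikimate (5-OH free)
Conditions: SmI2 (2.2 equiv), HMPA, THF (high dilution), −78 → −20 °C; aq. NH4Cl
Reagents that add atoms: none
Why: SmI2 transfers one electron to the chelated α-alkoxy aldehyde, the C5 ketyl radical anion adds to the unsubstituted β-carbon C6 of the 2-substituted acrylate, a second electron turns the C1 α-ester radical into a samarium(III) enolate, and this enolate expels the C2 acetate (E1cB) to leave the C1=C2 double bond. The closest known reaction type is the SmI2 ketyl–olefin reductive cyclisation onto acrylates run as a cyclisation/β-elimination sequence. The cyclohexene ring closes in the 6-endo-trig radical mode, preferred over 5-exo because C6 is the sterically free, polarity-matched terminus and the radical formed at C1 is tertiary and ester-stabilised. The new C5 stereocentre is controlled by the adjacent C4 centre: the bulky O–Sm group should lie anti to the C4–O bond on the convex face of the cis-fused dioxolane, which gives the 4,5-trans (5R) alcohol. The step needs electron transfer to the aldehyde before the acrylate and elimination towards C2 only; chelation of the α-alkoxy aldehyde, low temperature, the absence of a proton source and the single β-leaving group on the enolate should secure this, and both C2 epimers converge because C2 becomes sp2.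

Step 7
Reactants: 9 methyl 3,4-O-isopropylideneshikimate
Product: 12 methyl 3-O-acetylshikimate, via methyl shikimate 10 (not isolated), via cyclic 3,4-orthoacetate 11 (not isolated)
Conditions: TFA/H2O (9:1), 0 °C → rt, evaporate (toluene); MeC(OMe)3 (1.5 equiv), CSA (cat.), MeCN, rt; then AcOH/H2O (4:1), rt
Reagents that add atoms: trimethyl orthoacetate, COC(C)(OC)OC; water, O
Why: Aqueous acid cleaves the acetonide, the cis-3,4-diol then forms the five-membered cyclic orthoacetate in preference to the trans-4,5-diol, and kinetic acid hydrolysis of a cyclic orthoester opens to the axial ester, here the pseudoaxial allylic O3 acetate with O4 free (orthoester method for monoacylation of cis-diols).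

Step 8
Reactants: 12 methyl 3-O-acetylshikimate; 13 (R)-2-methylbutanoic acid
Product: 14 methyl (3R,4S,5R)-3-acetoxy-4,5-bis{[(2R)-2-methylbutanoyl]oxy}cyclohex-1-ene-1-carboxylate (target)
Conditions: 13 (3 equiv), DCC (3 equiv), DMAP (0.2 equiv), CH2Cl2, 0 °C → rt
Reagents that add atoms: none
Why: Steglich esterification of both remaining secondary hydroxyls under near-neutral conditions should avoid ketene formation, so the α-stereocentre of the acid is kept, and should leave little opportunity for 3→4 acetyl migration.

Compound list
1 | 2,3-O-isopropylidene-D-erythronolactone | CC1(C)O[C@@H]2COC(=O)[C@@H]2O1 | starting material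
2 | 2,3-O-isopropylidene-D-erythrofuranose (lactol, anomer mixture) | CC1(C)O[C@@H]2COC(O)[C@@H]2O1 | intermediate
3 | [(4R,5S)-2,2-dimethyl-5-vinyl-1,3-dioxolan-4-yl]methanol | C=C[C@@H]1OC(C)(C)O[C@@H]1CO | intermediate
4 | (4S,5S)-2,2-dimethyl-5-vinyl-1,3-dioxolane-4-carbaldehyde | C=C[C@@H]1OC(C)(C)O[C@@H]1C=O | intermediate
5 | methyl propiolate | C#CC(=O)OC | starting material
6 | diisobutylaluminium alkoxide of the Baylis–Hillman adduct of 4 (epimer mixture, not isolated) | COC(=O)C(=C)C(O[Al](CC(C)C)CC(C)C)[C@H]1OC(C)(C)O[C@H]1C=C | intermediate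
7 | methyl 2-{acetoxy[(4S,5S)-2,2-dimethyl-5-vinyl-1,3-dioxolan-4-yl]methyl}prop-2-enoate (epimer mixture at the acetoxy carbon) | COC(=O)C(=C)C(OC(C)=O)[C@H]1OC(C)(C)O[C@H]1C=C | intermediate
8 | methyl 2-{acetoxy[(4R,5R)-5-formyl-2,2-dimethyl-1,3-dioxolan-4-yl]methyl}prop-2-enoate (epimer mixture at the acetoxy carbon) | COC(=O)C(=C)C(OC(C)=O)[C@H]1OC(C)(C)O[C@H]1C=O | intermediate
9 | methyl 3,4-O-isopropylideneshikimate | COC(=O)C1=C[C@H]2OC(C)(C)O[C@H]2[C@H](O)C1 | intermediate
10 | methyl shikimate (not isolated) | COC(=O)C1=C[C@@H](O)[C@@H](O)[C@H](O)C1 | intermediate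
11 | methyl 3,4-O-(1-methoxyethylidene)shikimate (orthoester centre as a mixture, not isolated) | COC(=O)C1=C[C@H]2OC(C)(OC)O[C@H]2[C@H](O)C1 | intermediate
12 | methyl 3-O-acetylshikimate | COC(=O)C1=C[C@@H](OC(C)=O)[C@@H](O)[C@H](O)C1 | intermediate
13 | (R)-2-methylbutanoic acid | CC[C@@H](C)C(=O)O | starting material
14 | methyl (3R,4S,5R)-3-acetoxy-4,5-bis{[(2R)-2-methylbutanoyl]oxy}cyclohex-1-ene-1-carboxylate | COC(=O)C1=C[C@@H](OC(C)=O)[C@@H](OC(=O)[C@H](C)CC)[C@H](OC(=O)[C@H](C)CC)C1 | target

Total step count: 8. Longest linear sequence: 8 steps (1 → 14).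

Steps most likely to fail

1. Step 6. Electron transfer may go to the acrylate instead of the aldehyde, followed by loss of acetate and 1,4-elimination of the dioxolane oxygen. Intermolecular pinacol coupling, over-reduction of the γ-alkoxy enoate that is formed, or insufficient facial selectivity at C5 are further risks. The fallback sets out from 7 and comes back at 9. Treatment of 7 with MgBr2·OEt2 in THF would transpose the allylic acetate (SN2′) to methyl (Z)-2-(bromomethyl)-3-[(4R,5S)-2,2-dimethyl-5-vinyl-1,3-dioxolan-4-yl]prop-2-enoate F1. Ozonolysis of its vinyl group as in step 5 would give methyl (Z)-2-(bromomethyl)-3-[(4R,5R)-5-formyl-2,2-dimethyl-1,3-dioxolan-4-yl]prop-2-enoate F2. CrCl2 in THF at high dilution would then close the same C5–C6 bond by an intramolecular Nozaki–Hiyama-type allylation, returning to 9. The allylchromium is expected to react at its CH2 terminus because attack through the other terminus would give a cyclobutane.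

2. Step 7. The orthoester may open with the wrong regiochemistry, the acetyl group may migrate from the pseudoaxial O3 to the equatorial O4, or O5 may be acetylated through a mixed acyclic orthoester. The fallback sets out from 9 and comes back at 12. Aqueous TFA would give methyl shikimate 10, now isolated. Butane-2,3-dione, HC(OMe)3 and CSA in MeOH at reflux would protect the trans-diequatorial 4,5-diol as methyl 4,5-O-[(2S,3S)-2,3-dimethoxybutane-2,3-diyl]shikimate F3. Ac2O/pyridine would acetylate the only free hydroxyl to give the 3-O-acetyl butane-2,3-diacetal F4, and TFA/H2O would release 12.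

3. Step 5. Ozone may also attack the acrylate double bond, or the aldehyde may be over-oxidised when the end point is missed. The fallback sets out from 7 and comes back at 8. Catalytic K2OsO4 with NMO in acetone/water would dihydroxylate the more electron-rich vinyl group to methyl 2-{acetoxy[5-(1,2-dihydroxyethyl)-2,2-dimethyl-1,3-dioxolan-4-yl]methyl}prop-2-enoate F5 (cis-dioxolane, diol epimers). NaIO4 cleavage of this glycol would then give 8.

Further compounds
F1 | step 6 | methyl (Z)-2-(bromomethyl)-3-[(4R,5S)-2,2-dimethyl-5-vinyl-1,3-dioxolan-4-yl]prop-2-enoate | COC(=O)/C(CBr)=C/[C@H]1OC(C)(C)O[C@H]1C=C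
F2 | step 6 | methyl (Z)-2-(bromomethyl)-3-[(4R,5R)-5-formyl-2,2-dimethyl-1,3-dioxolan-4-yl]prop-2-enoate | COC(=O)/C(CBr)=C/[C@H]1OC(C)(C)O[C@H]1C=O
F3 | step 7 | methyl 4,5-O-[(2S,3S)-2,3-dimethoxybutane-2,3-diyl]shikimate | COC(=O)C1=C[C@@H](O)[C@H]2O[C@](C)(OC)[C@@](C)(OC)O[C@@H]2C1
F4 | step 7 | methyl 3-O-acetyl-4,5-O-[(2S,3S)-2,3-dimethoxybutane-2,3-diyl]shikimate | COC(=O)C1=C[C@@H](OC(C)=O)[C@H]2O[C@](C)(OC)[C@@](C)(OC)O[C@@H]2C1
F5 | step 5 | methyl 2-{acetoxy[5-(1,2-dihydroxyethyl)-2,2-dimethyl-1,3-dioxolan-4-yl]methyl}prop-2-enoate (cis-dioxolane, diol epimers) | COC(=O)C(=C)C(OC(C)=O)[C@H]1OC(C)(C)O[C@H]1C(O)CO
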